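Late in the alpha run, between 25.0 h and 40.0 h, target still gains 0.00157 M h⁻¹. That is no slower than the 0.00145 M h⁻¹ of its first 25.0 h, although solid substrate has fallen to 39.5%. So the pace does not follow the solid.

| flask | solid substrate | reagent | remark | time |
|---|---|---|---|---|
| gamma | 0.10 M | 1 equiv | run made earlier |  |
| alpha | 0.10 M | 5.1 equiv | run made earlier |  |
| zeta | 0.087 M | 1.1 equiv | run made earlier |  |
| cedar | 0.060 M | 0.740 equiv |  | 40 h |
| ash | 0.30 M | 1.70 equiv |  | 40 h |
| elm | 0.030 M | 1.10 equiv |  | 40 h |
| birch | 0.15 M | 4.40 equiv |  | 40 h |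
| maple | 0.10 M | 1.10 equiv |  | 40 h |

| run | time / h | target / % | solid substrate / % |
|---|---|---|---|
| gamma | 2.00 | 2.7 | 96.0 |
| gamma | 6.00 | 8.2 | 91.7 |
| gamma | 12.0 | 16.5 | 84.2 |
| gamma | 15.0 | 20.8 | 76.9 |
| gamma | 25.0 | 31.9 | 63.2 |
| gamma | 30.0 | 39.4 | 54.4 |
| gamma | 40.0 | 48.6 | 44.1 |
| alpha | 6.00 | 11.0 | 89.7 |
| alpha | 12.0 | 18.2 | 82.2 |
| alpha | 15.0 | 24.8 | 76.5 |
| alpha | 25.0 | 36.2 | 62.5 |
| alpha | 30.0 | 44.5 | 53.8 |
| alpha | 40.0 | 59.7 | 39.5 |
| zeta | 8.00 | 11.6 | 86.7 |
| zeta | 15.0 | 23.6 | 73.6 |
| zeta | 25.0 | 35.3 | 59.5 |
| zeta | 30.0 | 44.0 | 52.5 |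
| zeta | 40.0 | 55.5 | 34.2 |

(standard deviation of a reading: 1 percentage point)

* ranking by amount of target, in percent of the solid substrate charged, from high to low, at 40 h (cedar / ash / elm / birch / maple)
* the same order at 8.0 h (cedar / ash / elm / birch / maple)
* the amount of target, in percent of the solid substrate charged of the flask you put first, at 40 h
* the amount of target, in percent of the solid substrate charged of the flask you put last, at 40 h

- at the start none of the solid substrate is in solution
- what has only dissolved of solid substrate counts as not reacted
- a reading or a percentage of target counts all its forms, free or not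

Does it follow the reagent? Alpha has 5.10 times the equivalents of gamma, yet at 25.0 h alpha holds just 1.13 times gamma's target. I therefore read a step of fixed pace, a rate-limiting step that feeds the solution. Call it the feed F, the target made per litre per hour with reagent in excess, read from alpha's last reading as 0.00149 M h⁻¹.

What does F mean in percent? It is F times time over the charged [solid substrate], so at a fixed time, with reagent in excess, dilution raises the percentage. At 40 h, ash reaches 19.9% and birch 39.8%, both well inside their reagent. Elm would need 199%, which cannot be, so elm's solid lasts about 20.1 h.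

Where does the late end of the dilute flasks lie? Gamma's last reading misses 7.3 percentage points of its charge, and alpha's misses 0.8 points, so a loss opens when reagent is thin. Gamma stands at 0.814 of its feed value, which puts maple near 48.6%. Cedar has the fewest equivalents, so its target is capped at 0.740 of its charge, and I leave cedar against maple open. I put elm first, birch fourth and ash last, and I expect the order at 8.0 h to follow dilution.

The forecast gave elm > cedar > maple > birch > ash at 40.0 h, elm > cedar > maple > birch > ash at 8.00 h, top 80% and low 20%, on the ground of “a nearly fixed absolute rate rather than a fixed percentage rate”, and unlike me it commits to a top value.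

    reagent + target ⇌ idle adduct, settled at all times (K = 74.0 L mol⁻¹)
    crystals ⇌ target, rate k2*(cs2 - [target]) while solid is left; crystals form when [target] > cs2 (solubility = 0.0560 M, k = 6.50 × 10⁻⁵ s⁻¹)
    solid substrate ⇌ dissolved substrate, rate k3*(cs3 - [dissolved substrate]) while solid is left; crystals form when [dissolved substrate] > cs3 (solubility = 6.70 mM, k = 6.30 × 10⁻⁵ s⁻¹)
    dissolved substrate + reagent → target (k = 0.0170 L mol⁻¹ s⁻¹)
    2 dissolved substrate → side product (k = 0.160 L mol⁻¹ s⁻¹)

The flask gives elm > maple > cedar > birch > ash at 40.0 h and elm > cedar > maple > birch > ash at 8.00 h, with top 57.1% and low 20.0%. Elm ends with 42.9% as side product beside that target. F gave ash 19.9%, against the 20.0% found. Carried to 6.0 d, the same ash flask comes to 71.6% by F, and its target there stands at 71.2%.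

(The numbers in the tables are simulated with constants of no real substance, noise included.)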